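**Plan**

- Retrosynthesis (carotenoid numbering; in each ring C1 = CMe2, C2 = CH2, C3 = CHOH, C4 = CHOSO3H, C5 = CHMe, C6 = CH carrying chain carbon C7). The cuts are: both O4–S bonds; both C7=C8 bonds (two C10 sulfones plus the C20 dialdehyde crocetindial); one C1–CH3 bond; the ring bond C2–C3; then C6–C7 and C4–C5.
- Enabling feature: in each cyclohexane ring the carbinol carbon C3 lies 1,3 to the quaternary carbon C1 across the single ring methylene C2, next to the oxygenated C4. With one C1 methyl read as =CH2, C3(OH)–C2H2–C1(=CH2) is a homoallylic alcohol. It is therefore the product of an intramolecular carbonyl-ene reaction between an α-silyloxy aldehyde (C3) and an isopropenyl group C1(CH3)=C2H2 on C6.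
- Forward order: crotylboration (C4–C5), γ-lactone template, enolate alkylation (C6–C7), methyl ketone, isopropenyl group, aldehyde, ene ring closure (C2–C3), hydromethylation of C1=CH2, sulfone, twofold Julia–Kocienski union, desilylation, O4-sulfation.
- Stereochemistry: C4 and C5 from catalyst-controlled syn-crotylboration; C6 from alkylation anti to the cis lactone substituents; C3 from the chair ene transition state. Chain geometry comes from all-E crocetindial and E-selective olefination; the sulfate site from stannylene activation of the equatorial O4.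

Key step: step 9

Assumption: the target is taken as the free-acid form of the 4,4'-disulfate as drawn, so the sulfation ends with a cold proton exchange; 2,2-dimethoxyacetaldehyde is used anhydrous (commercial aqueous solution, extracted and dried).

**Route**

Step 1
Reactants: 1 2,2-dimethoxyacetaldehyde; 2 (Z)-crotylboronic acid pinacol ester
Product: 3 (2S,3R)-1,1-dimethoxy-3-methylpent-4-en-2-ol
Conditions: (S)-3,3'-bis(2,4,6-triisopropylphenyl)-1,1'-binaphthyl-2,2'-diyl hydrogen phosphate ((S)-TRIP, 5 mol%), 4 Å MS, toluene, −30 °C; aq. NaHCO3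
Reagents that add atoms: none
Why: Chiral-phosphoric-acid-catalysed crotylboration through a closed six-membered chair transition state, in which the (Z)-boronate should give the syn C4-OH/C5-Me pair and the (S)-catalyst should select the aldehyde face that makes C4 (2S) and C5 (3R).

Step 2
Reactants: 3 (2S,3R)-1,1-dimethoxy-3-methylpent-4-en-2-ol
Product: 5 (3R,4S)-5,5-dimethoxy-3-methylpentane-1,4-diol, via 9-BBN adduct 4 (not isolated)
Conditions: 9-BBN (2.2 equiv), THF, 0 °C to rt; then NaOH, H2O2, 0 °C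
Reagents that add atoms: 9-borabicyclo[3.3.1]nonane (B1C2CCCC1CCC2, boron in 4 only); hydrogen peroxide (OO)
Why: Anti-Markovnikov hydroboration–oxidation of the terminal vinyl group, which should give the primary alcohol (future C1) without touching C4 or C5.

Step 3
Reactants: 5 (3R,4S)-5,5-dimethoxy-3-methylpentane-1,4-diol
Product: 7 (4R,5S)-5-(dimethoxymethyl)-4-methyloxolan-2-one, via lactol 6 (not isolated)
Conditions: TEMPO (2,2,6,6-tetramethylpiperidin-1-oxyl, 10 mol%), PhI(OAc)2 (2.2 equiv), CH2Cl2, rt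
Reagents that add atoms: none
Why: Nitroxyl-catalysed oxidative lactonisation of a 1,4-diol (primary alcohol to aldehyde, lactol, then lactone), which should carry the cis C4/C5 relationship into the ring unchanged.

Step 4
Reactants: 7 (4R,5S)-5-(dimethoxymethyl)-4-methyloxolan-2-one
Product: 9 (3S,4R,5S)-3-[(benzyloxy)methyl]-5-(dimethoxymethyl)-4-methyloxolan-2-one, via lithium enolate 8 (not isolated)
Conditions: LiN(iPr)2, THF, −78 °C; then BnOCH2Cl, −78 to −40 °C
Reagents that add atoms: lithium diisopropylamide (CC(C)N([Li])C(C)C, lithium in 8 only); benzyl chloromethyl ether (ClCOCc1ccccc1)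
Why: Lactone enolate alkylation in which the electrophile should enter anti to the cis C5-methyl and C4-dimethoxymethyl groups (both on one face), setting C6 (3S) with C7 trans to the methyl group.

Step 5
Reactants: 9 (3S,4R,5S)-3-[(benzyloxy)methyl]-5-(dimethoxymethyl)-4-methyloxolan-2-one
Product: 10 (3S,4R,5S)-3-[(benzyloxy)methyl]-5-hydroxy-6,6-dimethoxy-4-methylhexan-2-one
Conditions: MeLi (1.05 equiv), THF, −78 °C; sat. NH4Cl at −78 °C
Reagents that add atoms: methyllithium ([Li]C)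
Why: Mono-addition of an organolithium to a γ-lactone, where the tetrahedral lithium adduct should persist at −78 °C and collapse only on quench, giving the methyl ketone (C1, C2) without touching C4–C6.

Step 6
Reactants: 10 (3S,4R,5S)-3-[(benzyloxy)methyl]-5-hydroxy-6,6-dimethoxy-4-methylhexan-2-one
Product: 11 (3S,4R,5S)-3-[(benzyloxy)methyl]-5-[(tert-butyldimethylsilyl)oxy]-6,6-dimethoxy-4-methylhexan-2-one
Conditions: TBSCl, imidazole, DMF, rt
Reagents that add atoms: tert-butyldimethylsilyl chloride (CC(C)(C)[Si](C)(C)Cl)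
Why: Silylation of the secondary alcohol under weakly basic conditions, which should protect O4 and fix the open keto form without epimerising C6.

Step 7
Reactants: 11 (3S,4R,5S)-3-[(benzyloxy)methyl]-5-[(tert-butyldimethylsilyl)oxy]-6,6-dimethoxy-4-methylhexan-2-one
Product: 12 tert-butyl{[(2S,3R,4R)-4-[(benzyloxy)methyl]-1,1-dimethoxy-3,5-dimethylhex-5-en-2-yl]oxy}dimethylsilane
Conditions: Cp2TiMe2 (3 equiv), toluene/THF, 65 °C, dark
Reagents that add atoms: dimethyltitanocene (C[Ti](C)(C1C=CC=C1)C1C=CC=C1)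
Why: Petasis methylenation, in which the titanium methylidene Cp2Ti=CH2 formed thermally from Cp2TiMe2 with loss of methane is non-basic and free of aluminium Lewis acid, so the methyl ketone should become the isopropenyl group without enolising the α-stereocentre C6, eliminating the β-benzyloxy group or opening the acetal.

Step 8
Reactants: 12 tert-butyl{[(2S,3R,4R)-4-[(benzyloxy)methyl]-1,1-dimethoxy-3,5-dimethylhex-5-en-2-yl]oxy}dimethylsilane
Product: 14 (2S,3R,4R)-4-[(benzyloxy)methyl]-2-[(tert-butyldimethylsilyl)oxy]-3,5-dimethylhex-5-enal, via collidinium salt 13 (not isolated)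
Conditions: Et3SiOTf, 2,4,6-collidine, CH2Cl2, 0 °C; then H2O
Reagents that add atoms: triethylsilyl triflate (CC[Si](CC)(CC)OS(=O)(=O)C(F)(F)F, triflate in 13 only); 2,4,6-collidine (Cc1cc(C)nc(C)c1, in 13 only); water (O)
Why: Silyl-triflate/pyridine-base cleavage of a dimethyl acetal through a collidinium N,O-acetal that water hydrolyses near neutrality, so the silyl ether, the 1,1-disubstituted alkene and the α-stereocentre C4 should survive.

Step 9
Reactants: 14 (2S,3R,4R)-4-[(benzyloxy)methyl]-2-[(tert-butyldimethylsilyl)oxy]-3,5-dimethylhex-5-enal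
Product: 15 (1R,2S,3R,4R)-4-[(benzyloxy)methyl]-2-[(tert-butyldimethylsilyl)oxy]-3-methyl-5-methylidenecyclohexan-1-ol
Conditions: Me2AlCl (1.5 equiv), CH2Cl2, −78 to −40 °C; 1 M HCl work-up
Reagents that add atoms: none
Why: Me2AlCl binds the aldehyde oxygen, the terminal alkene carbon C2 of the isopropenyl group attacks C3, and a hydrogen of the isopropenyl methyl group passes to the oxygen in one asynchronous six-centre event, so the former methyl becomes the exocyclic C1=CH2 and the former =CH2 becomes ring C2. The closest known reaction type is the Me2AlCl-promoted type 2 intramolecular carbonyl-ene cyclisation of 5-methylhex-5-enals to 3-methylidenecyclohexanols. The cyclohexane ring closes in the 6-exo mode with respect to the C=O group and endo with respect to the C=C bond, the ene unit being tethered through its central carbon C1. The new stereocentre C3 is fixed by the chair transition state in which the O4-silyloxy, C5-methyl and C6-CH2OBn groups are equatorial and the carbonyl oxygen is axial, the only position from which it can reach the allylic methyl hydrogen, so the axial 3-OH cis to O4 (1R in 15) should result. The step needs C2–C3 closure with hydrogen loss from the methyl group, not hydrogen loss from C6–H, chloride capture or elimination into the ring: the isopropenyl group is the only ene donor, six is the only feasible ring size, the C6–H bond lies on the ring face opposite the axial oxygen, and Me2AlCl removes the acidic proton of the product complex as methane.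

Step 10
Reactants: 15 (1R,2S,3R,4R)-4-[(benzyloxy)methyl]-2-[(tert-butyldimethylsilyl)oxy]-3-methyl-5-methylidenecyclohexan-1-ol
Product: 17 (1R,2S,3R,4R)-4-[(benzyloxy)methyl]-2-[(tert-butyldimethylsilyl)oxy]-3,5,5-trimethylcyclohexan-1-ol, via sulfonyl hydrazide 16 (not isolated)
Conditions: Fe(acac)3 (50 mol%), PhSiH3, n-C8H17SO2NHNH2, aq. CH2O, THF/MeOH, rt; then MeOH, 60 °C
Reagents that add atoms: formaldehyde (C=O); octane-1-sulfonohydrazide (CCCCCCCCS(=O)(=O)NN, in 16 only)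
Why: Mukaiyama-type hydrogen-atom-transfer hydromethylation, in which an iron hydride delivers H to the exocyclic CH2, the tertiary C1 radical adds to the formaldehyde sulfonylhydrazone formed in the flask, and the hydrazide loses sulfinate and N2 on warming, so C1 should become the gem-dimethyl quaternary carbon with no new stereocentre.

Step 11
Reactants: 17 (1R,2S,3R,4R)-4-[(benzyloxy)methyl]-2-[(tert-butyldimethylsilyl)oxy]-3,5,5-trimethylcyclohexan-1-ol
Product: 18 (1R,2S,3R,4R)-2-[(tert-butyldimethylsilyl)oxy]-4-(hydroxymethyl)-3,5,5-trimethylcyclohexan-1-ol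
Conditions: H2 (1 atm), Pd/C, EtOAc, rt
Reagents that add atoms: none
Why: Hydrogenolysis of the benzyl ether, which should be clean because no alkene remains and the silyl ether is stable in ethyl acetate.

Step 12
Reactants: 18 (1R,2S,3R,4R)-2-[(tert-butyldimethylsilyl)oxy]-4-(hydroxymethyl)-3,5,5-trimethylcyclohexan-1-ol
Product: 19 (1R,2S,3R,4R)-2-[(tert-butyldimethylsilyl)oxy]-3,5,5-trimethyl-4-{[(1-phenyl-1H-tetrazol-5-yl)sulfanyl]methyl}cyclohexan-1-ol
Conditions: 1-phenyl-1H-tetrazole-5-thiol, PPh3, DIAD, THF, 0 °C to rt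
Reagents that add atoms: 1-phenyl-1H-tetrazole-5-thiol (Sc1nnnn1-c1ccccc1)
Why: Mitsunobu thioetherification, which should be selective for the primary C7 alcohol over the axial 3-OH shielded by the syn-axial C1 methyl group.

Step 13
Reactants: 19 (1R,2S,3R,4R)-2-[(tert-butyldimethylsilyl)oxy]-3,5,5-trimethyl-4-{[(1-phenyl-1H-tetrazol-5-yl)sulfanyl]methyl}cyclohexan-1-ol
Product: 21 (1R,2S,3R,4R)-2-[(tert-butyldimethylsilyl)oxy]-3,5,5-trimethyl-4-{[(1-phenyl-1H-tetrazol-5-yl)sulfonyl]methyl}cyclohexan-1-ol, via sulfoxide 20 (not isolated)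
Conditions: (NH4)6Mo7O24·4H2O (cat.), 30% H2O2, EtOH, 0 °C to rt
Reagents that add atoms: hydrogen peroxide (OO)
Why: Molybdate-catalysed oxidation of the sulfide to the sulfone, which should be chemoselective because the molecule holds no alkene and no other oxidisable group.

Step 14
Reactants: 21 (1R,2S,3R,4R)-2-[(tert-butyldimethylsilyl)oxy]-3,5,5-trimethyl-4-{[(1-phenyl-1H-tetrazol-5-yl)sulfonyl]methyl}cyclohexan-1-ol (2.4 equiv); 22 crocetindial
Product: 24 (3R,4S,5R,6R,3'R,4'S,5'R,6'R)-4,4'-bis[(tert-butyldimethylsilyl)oxy]-5,6,5',6'-tetrahydro-β,β-carotene-3,3'-diol, via mono-olefinated aldehyde 23 (not isolated)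
Conditions: KN(SiMe3)2 added to 21 and 22, THF, −78 °C to rt, dark, argon; sat. NH4Cl
Reagents that add atoms: none
Why: Twofold Julia–Kocienski olefination, in which the α-sulfonyl carbanion (more acidic than the free 3-OH) adds to each formyl group and Smiles rearrangement with loss of SO2 and tetrazolone should give both C7=C8 bonds with E geometry, the ring stereocentres being remote and non-epimerisable.

Step 15
Reactants: 24 (3R,4S,5R,6R,3'R,4'S,5'R,6'R)-4,4'-bis[(tert-butyldimethylsilyl)oxy]-5,6,5',6'-tetrahydro-β,β-carotene-3,3'-diol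
Product: 25 (3R,4S,5R,6R,3'R,4'S,5'R,6'R)-5,6,5',6'-tetrahydro-β,β-carotene-3,4,3',4'-tetrol
Conditions: Bu4NF, THF, rt, dark, argon; sat. NH4Cl
Reagents that add atoms: none
Why: Fluoride desilylation, which is mild enough for the polyene and should free both cis-3,4-diols (any base-induced silyl shift between O4 and O3 in step 14 is of no consequence here).

Step 16
Reactants: 25 (3R,4S,5R,6R,3'R,4'S,5'R,6'R)-5,6,5',6'-tetrahydro-β,β-carotene-3,4,3',4'-tetrol
Product: 27 (3R,4S,5R,6R,3'R,4'S,5'R,6'R)-5,6,5',6'-tetrahydro-β,β-carotene-3,4,3',4'-tetrol 4,4'-bis(hydrogen sulfate) (CNP0202532.2), via bis-stannylene acetal 26 (not isolated)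
Conditions: Bu2SnO (2.2 equiv), MeOH/toluene, reflux, dark; evaporate; SO3·NMe3 (2.4 equiv), 1,4-dioxane/DMF, rt; then H+-form cation-exchange resin, MeOH, 0 °C
Reagents that add atoms: dibutyltin oxide (CCCC[Sn](=O)CCCC, tin in 26 only); sulfur trioxide–trimethylamine (C[N+](C)(C)S(=O)(=O)[O-])
Why: Stannylene-acetal-directed regioselective O-sulfation, in which the dibutylstannylene acetal of each cis-3,4-diol activates the equatorial O4 while the axial O3 is also shielded by the syn-axial C1 methyl group, so SO3 should be delivered to O4 on both rings.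

**Compound list**

1 | 2,2-dimethoxyacetaldehyde | COC(OC)C=O | starting material
2 | (Z)-crotylboronic acid pinacol ester | C/C=C\CB1OC(C)(C)C(C)(C)O1 | starting material
3 | (2S,3R)-1,1-dimethoxy-3-methylpent-4-en-2-ol | COC(OC)[C@@H](O)[C@H](C)C=C | intermediate
4 | 9-[(3R,4S)-4-(9-borabicyclo[3.3.1]nonan-9-yloxy)-5,5-dimethoxy-3-methylpentyl]-9-borabicyclo[3.3.1]nonane | COC(OC)[C@@H](OB1C2CCCC1CCC2)[C@H](C)CCB1C2CCCC1CCC2 | intermediate
5 | (3R,4S)-5,5-dimethoxy-3-methylpentane-1,4-diol | COC(OC)[C@@H](O)[C@H](C)CCO | intermediate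
6 | (4R,5S)-5-(dimethoxymethyl)-4-methyloxolan-2-ol (anomers) | COC(OC)[C@H]1OC(O)C[C@H]1C | intermediate
7 | (4R,5S)-5-(dimethoxymethyl)-4-methyloxolan-2-one | COC(OC)[C@H]1OC(=O)C[C@H]1C | intermediate
8 | lithium (4R,5S)-5-(dimethoxymethyl)-4-methyl-4,5-dihydrofuran-2-olate | COC(OC)[C@H]1OC(O[Li])=C[C@H]1C | intermediate
9 | (3S,4R,5S)-3-[(benzyloxy)methyl]-5-(dimethoxymethyl)-4-methyloxolan-2-one | COC(OC)[C@H]1OC(=O)[C@H](COCc2ccccc2)[C@H]1C | intermediate
10 | (3S,4R,5S)-3-[(benzyloxy)methyl]-5-hydroxy-6,6-dimethoxy-4-methylhexan-2-one | COC(OC)[C@@H](O)[C@H](C)[C@@H](COCc1ccccc1)C(C)=O | intermediate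
11 | (3S,4R,5S)-3-[(benzyloxy)methyl]-5-[(tert-butyldimethylsilyl)oxy]-6,6-dimethoxy-4-methylhexan-2-one | COC(OC)[C@@H](O[Si](C)(C)C(C)(C)C)[C@H](C)[C@@H](COCc1ccccc1)C(C)=O | intermediate
12 | tert-butyl{[(2S,3R,4R)-4-[(benzyloxy)methyl]-1,1-dimethoxy-3,5-dimethylhex-5-en-2-yl]oxy}dimethylsilane | COC(OC)[C@@H](O[Si](C)(C)C(C)(C)C)[C@H](C)[C@@H](COCc1ccccc1)C(C)=C | intermediate
13 | 1-[(2S,3R,4R)-4-[(benzyloxy)methyl]-2-[(tert-butyldimethylsilyl)oxy]-1-methoxy-3,5-dimethylhex-5-en-1-yl]-2,4,6-trimethylpyridin-1-ium trifluoromethanesulfonate (C1 epimers) | COC([n+]1c(C)cc(C)cc1C)[C@@H](O[Si](C)(C)C(C)(C)C)[C@H](C)[C@@H](COCc1ccccc1)C(C)=C.[O-]S(=O)(=O)C(F)(F)F | intermediate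
14 | (2S,3R,4R)-4-[(benzyloxy)methyl]-2-[(tert-butyldimethylsilyl)oxy]-3,5-dimethylhex-5-enal | O=C[C@@H](O[Si](C)(C)C(C)(C)C)[C@H](C)[C@@H](COCc1ccccc1)C(C)=C | intermediate
15 | (1R,2S,3R,4R)-4-[(benzyloxy)methyl]-2-[(tert-butyldimethylsilyl)oxy]-3-methyl-5-methylidenecyclohexan-1-ol | c1ccccc1COC[C@@H]1[C@@H](C)[C@H](O[Si](C)(C)C(C)(C)C)[C@H](O)CC1=C | intermediate
16 | N'-{[(2R,3R,4S,5R)-2-[(benzyloxy)methyl]-4-[(tert-butyldimethylsilyl)oxy]-5-hydroxy-1,3-dimethylcyclohexyl]methyl}octane-1-sulfonohydrazide (C1 epimers) | c1ccccc1COC[C@@H]1[C@@H](C)[C@H](O[Si](C)(C)C(C)(C)C)[C@H](O)CC1(C)CNNS(=O)(=O)CCCCCCCC | intermediate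
17 | (1R,2S,3R,4R)-4-[(benzyloxy)methyl]-2-[(tert-butyldimethylsilyl)oxy]-3,5,5-trimethylcyclohexan-1-ol | c1ccccc1COC[C@@H]1[C@@H](C)[C@H](O[Si](C)(C)C(C)(C)C)[C@H](O)CC1(C)C | intermediate
18 | (1R,2S,3R,4R)-2-[(tert-butyldimethylsilyl)oxy]-4-(hydroxymethyl)-3,5,5-trimethylcyclohexan-1-ol | OC[C@@H]1[C@@H](C)[C@H](O[Si](C)(C)C(C)(C)C)[C@H](O)CC1(C)C | intermediate
19 | (1R,2S,3R,4R)-2-[(tert-butyldimethylsilyl)oxy]-3,5,5-trimethyl-4-{[(1-phenyl-1H-tetrazol-5-yl)sulfanyl]methyl}cyclohexan-1-ol | c1ccccc1-n1nnnc1SC[C@@H]1[C@@H](C)[C@H](O[Si](C)(C)C(C)(C)C)[C@H](O)CC1(C)C | intermediate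
20 | (1R,2S,3R,4R)-2-[(tert-butyldimethylsilyl)oxy]-3,5,5-trimethyl-4-{[(1-phenyl-1H-tetrazol-5-yl)sulfinyl]methyl}cyclohexan-1-ol (sulfur epimers) | c1ccccc1-n1nnnc1S(=O)C[C@@H]1[C@@H](C)[C@H](O[Si](C)(C)C(C)(C)C)[C@H](O)CC1(C)C | intermediate
21 | (1R,2S,3R,4R)-2-[(tert-butyldimethylsilyl)oxy]-3,5,5-trimethyl-4-{[(1-phenyl-1H-tetrazol-5-yl)sulfonyl]methyl}cyclohexan-1-ol | c1ccccc1-n1nnnc1S(=O)(=O)C[C@@H]1[C@@H](C)[C@H](O[Si](C)(C)C(C)(C)C)[C@H](O)CC1(C)C | intermediate
22 | crocetindial, (2E,4E,6E,8E,10E,12E,14E)-2,6,11,15-tetramethylhexadeca-2,4,6,8,10,12,14-heptaenedial | CC(/C=C/C=C(C)/C=O)=C\C=C\C=C(C)\C=C\C=C(C)\C=O | starting material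
23 | (2E,4E,6E,8E,10E,12E,14E,16E)-17-[(1R,4R,5S,6R)-5-[(tert-butyldimethylsilyl)oxy]-4-hydroxy-2,2,6-trimethylcyclohexyl]-2,6,11,15-tetramethylheptadeca-2,4,6,8,10,12,14,16-octaenal | CC(/C=C/C=C(C)/C=O)=C\C=C\C=C(C)\C=C\C=C(C)\C=C\[C@@H]1[C@@H](C)[C@H](O[Si](C)(C)C(C)(C)C)[C@H](O)CC1(C)C | intermediate
24 | (all-E,3R,4S,5R,6R,3'R,4'S,5'R,6'R)-4,4'-bis[(tert-butyldimethylsilyl)oxy]-5,6,5',6'-tetrahydro-β,β-carotene-3,3'-diol | CC(/C=C/C=C(C)/C=C/[C@@H]1[C@@H](C)[C@H](O[Si](C)(C)C(C)(C)C)[C@H](O)CC1(C)C)=C\C=C\C=C(C)\C=C\C=C(C)\C=C\[C@@H]1[C@@H](C)[C@H](O[Si](C)(C)C(C)(C)C)[C@H](O)CC1(C)C | intermediate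
25 | (all-E,3R,4S,5R,6R,3'R,4'S,5'R,6'R)-5,6,5',6'-tetrahydro-β,β-carotene-3,4,3',4'-tetrol | CC(/C=C/C=C(C)/C=C/[C@@H]1[C@@H](C)[C@H](O)[C@H](O)CC1(C)C)=C\C=C\C=C(C)\C=C\C=C(C)\C=C\[C@@H]1[C@@H](C)[C@H](O)[C@H](O)CC1(C)C | intermediate
26 | 3,4:3',4'-bis-O-(dibutylstannanediyl) derivative of tetrol 25 | CC(/C=C/C=C(C)/C=C/[C@@H]1[C@@H](C)[C@@H]2O[Sn](CCCC)(CCCC)O[C@@H]2CC1(C)C)=C\C=C\C=C(C)\C=C\C=C(C)\C=C\[C@@H]1[C@@H](C)[C@@H]2O[Sn](CCCC)(CCCC)O[C@@H]2CC1(C)C | intermediate
27 | (all-E,3R,4S,5R,6R,3'R,4'S,5'R,6'R)-5,6,5',6'-tetrahydro-β,β-carotene-3,4,3',4'-tetrol 4,4'-bis(hydrogen sulfate), CNP0202532.2 | CC(/C=C/C=C(C)/C=C/[C@@H]1[C@@H](C)[C@H](OS(=O)(=O)O)[C@H](O)CC1(C)C)=C\C=C\C=C(C)\C=C\C=C(C)\C=C\[C@@H]1[C@@H](C)[C@H](OS(=O)(=O)O)[C@H](O)CC1(C)C | target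

**Summary and risks**

Total step count: 16
Longest linear sequence: 16 steps (from 1; 22 enters at step 14 as a purchased compound)

Steps most likely to fail:

1. Step 9. Facial selectivity at C3 may erode if the chair with an equatorial aldehyde oxygen, or a stepwise cationic closure, competes. The fallback sets out from 14 and sets C3 by ketone reduction instead of by the ene transition state. The cyclisation is run without regard to C3 and should give (1S,2S,3R,4R)-4-[(benzyloxy)methyl]-2-[(tert-butyldimethylsilyl)oxy]-3-methyl-5-methylidenecyclohexan-1-ol F1 beside 15. Hydromethylation of the mixture as in step 10 should pass through N'-{[(2R,3R,4S,5S)-2-[(benzyloxy)methyl]-4-[(tert-butyldimethylsilyl)oxy]-5-hydroxy-1,3-dimethylcyclohexyl]methyl}octane-1-sulfonohydrazide F2 beside 16 and should give (1S,2S,3R,4R)-4-[(benzyloxy)methyl]-2-[(tert-butyldimethylsilyl)oxy]-3,5,5-trimethylcyclohexan-1-ol F3 beside 17. Dess–Martin periodinane in CH2Cl2 should then oxidise both epimers to the single ketone (2S,3R,4R)-4-[(benzyloxy)methyl]-2-[(tert-butyldimethylsilyl)oxy]-3,5,5-trimethylcyclohexan-1-one F4 without touching C4. Reduction of F4 with LiBH(sec-Bu)3 in THF at −78 °C should give the axial alcohol, because the axial C1 methyl group blocks axial hydride attack, and the route is rejoined at 17.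

2. Step 14. The hindered α-sulfonyl carbanion may add slowly to the weakly electrophilic polyene dialdehyde, with self-condensation of the sulfone anion, an incomplete second olefination or poor E/Z control. The fallback sets out from 18 and builds the chain by the C15 + C10 + C15 Wittig scheme. TEMPO/PhI(OAc)2 should oxidise the primary alcohol only and give (1R,4R,5S,6R)-5-[(tert-butyldimethylsilyl)oxy]-4-hydroxy-2,2,6-trimethylcyclohexane-1-carbaldehyde F5 with the secondary alcohol intact. Horner–Wadsworth–Emmons reaction with triethyl 3-methyl-4-phosphonocrotonate and LiN(SiMe3)2 should give ethyl (2E,4E)-5-[(1R,4R,5S,6R)-5-[(tert-butyldimethylsilyl)oxy]-4-hydroxy-2,2,6-trimethylcyclohexyl]-3-methylpenta-2,4-dienoate F6 as the main isomer. Reduction with i-Bu2AlH in toluene at −78 °C should give (2E,4E)-5-[(1R,4R,5S,6R)-5-[(tert-butyldimethylsilyl)oxy]-4-hydroxy-2,2,6-trimethylcyclohexyl]-3-methylpenta-2,4-dien-1-ol F7 as the allylic alcohol. PPh3·HBr in CH2Cl2 should convert it into [(2E,4E)-5-[(1R,4R,5S,6R)-5-[(tert-butyldimethylsilyl)oxy]-4-hydroxy-2,2,6-trimethylcyclohexyl]-3-methylpenta-2,4-dien-1-yl]triphenylphosphonium bromide F8 by allylic substitution. A double Wittig reaction of F8 with commercial 2,7-dimethylocta-2,4,6-trienedial (NaOMe, CH2Cl2/MeOH) should pass through the mono-condensed aldehyde (2E,4E,6E,8E,10E,12E)-13-[(1R,4R,5S,6R)-5-[(tert-butyldimethylsilyl)oxy]-4-hydroxy-2,2,6-trimethylcyclohexyl]-2,7,11-trimethyltrideca-2,4,6,8,10,12-hexaenal F9 and then, after thermal Z-to-E equilibration, rejoin the route at 24.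

3. Step 16. Regiocontrol between O4 and O3 may be lost, over-sulfation may occur, or the polyene may degrade during stannylene formation at reflux. The fallback sets out from 24 and uses the oxygen differentiation that the O4 silyl ethers provide, on condition that they have not shifted to O3 in step 14. Ac2O/DMAP/pyridine should give (all-E,3R,4S,5R,6R,3'R,4'S,5'R,6'R)-4,4'-bis[(tert-butyldimethylsilyl)oxy]-5,6,5',6'-tetrahydro-β,β-carotene-3,3'-diyl diacetate F10 by acylation of both free 3-hydroxy groups. HF·pyridine in THF/pyridine, which does not promote acyl migration, should remove the silyl groups to give (all-E,3R,4S,5R,6R,3'R,4'S,5'R,6'R)-4,4'-dihydroxy-5,6,5',6'-tetrahydro-β,β-carotene-3,3'-diyl diacetate F11 with both O4 positions free. SO3·pyridine in DMF should sulfate these positions to give (all-E,3R,4S,5R,6R,3'R,4'S,5'R,6'R)-4,4'-bis(sulfooxy)-5,6,5',6'-tetrahydro-β,β-carotene-3,3'-diyl diacetate F12 as its pyridinium salt. K2CO3 in MeOH followed by cold proton exchange should remove the acetates and rejoin the route at 27.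

**Further compounds**

F1 | step 9 | (1S,2S,3R,4R)-4-[(benzyloxy)methyl]-2-[(tert-butyldimethylsilyl)oxy]-3-methyl-5-methylidenecyclohexan-1-ol | c1ccccc1COC[C@@H]1[C@@H](C)[C@H](O[Si](C)(C)C(C)(C)C)[C@@H](O)CC1=C
F2 | step 9 | N'-{[(2R,3R,4S,5S)-2-[(benzyloxy)methyl]-4-[(tert-butyldimethylsilyl)oxy]-5-hydroxy-1,3-dimethylcyclohexyl]methyl}octane-1-sulfonohydrazide (C1 epimers) | c1ccccc1COC[C@@H]1[C@@H](C)[C@H](O[Si](C)(C)C(C)(C)C)[C@@H](O)CC1(C)CNNS(=O)(=O)CCCCCCCC
F3 | step 9 | (1S,2S,3R,4R)-4-[(benzyloxy)methyl]-2-[(tert-butyldimethylsilyl)oxy]-3,5,5-trimethylcyclohexan-1-ol | c1ccccc1COC[C@@H]1[C@@H](C)[C@H](O[Si](C)(C)C(C)(C)C)[C@@H](O)CC1(C)C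
F4 | step 9 | (2S,3R,4R)-4-[(benzyloxy)methyl]-2-[(tert-butyldimethylsilyl)oxy]-3,5,5-trimethylcyclohexan-1-one | c1ccccc1COC[C@@H]1[C@@H](C)[C@H](O[Si](C)(C)C(C)(C)C)C(=O)CC1(C)C
F5 | step 14 | (1R,4R,5S,6R)-5-[(tert-butyldimethylsilyl)oxy]-4-hydroxy-2,2,6-trimethylcyclohexane-1-carbaldehyde | O=C[C@@H]1[C@@H](C)[C@H](O[Si](C)(C)C(C)(C)C)[C@H](O)CC1(C)C
F6 | step 14 | ethyl (2E,4E)-5-[(1R,4R,5S,6R)-5-[(tert-butyldimethylsilyl)oxy]-4-hydroxy-2,2,6-trimethylcyclohexyl]-3-methylpenta-2,4-dienoate | CCOC(=O)/C=C(C)/C=C/[C@@H]1[C@@H](C)[C@H](O[Si](C)(C)C(C)(C)C)[C@H](O)CC1(C)C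
F7 | step 14 | (2E,4E)-5-[(1R,4R,5S,6R)-5-[(tert-butyldimethylsilyl)oxy]-4-hydroxy-2,2,6-trimethylcyclohexyl]-3-methylpenta-2,4-dien-1-ol | OC/C=C(C)/C=C/[C@@H]1[C@@H](C)[C@H](O[Si](C)(C)C(C)(C)C)[C@H](O)CC1(C)C
F8 | step 14 | [(2E,4E)-5-[(1R,4R,5S,6R)-5-[(tert-butyldimethylsilyl)oxy]-4-hydroxy-2,2,6-trimethylcyclohexyl]-3-methylpenta-2,4-dien-1-yl]triphenylphosphonium bromide | [Br-].c1ccccc1[P+](c1ccccc1)(c1ccccc1)C/C=C(C)/C=C/[C@@H]1[C@@H](C)[C@H](O[Si](C)(C)C(C)(C)C)[C@H](O)CC1(C)C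
F9 | step 14 | (2E,4E,6E,8E,10E,12E)-13-[(1R,4R,5S,6R)-5-[(tert-butyldimethylsilyl)oxy]-4-hydroxy-2,2,6-trimethylcyclohexyl]-2,7,11-trimethyltrideca-2,4,6,8,10,12-hexaenal | CC(/C=C/C=C(C)/C=C/[C@@H]1[C@@H](C)[C@H](O[Si](C)(C)C(C)(C)C)[C@H](O)CC1(C)C)=C\C=C\C=C(C)\C=O
F10 | step 16 | (all-E,3R,4S,5R,6R,3'R,4'S,5'R,6'R)-4,4'-bis[(tert-butyldimethylsilyl)oxy]-5,6,5',6'-tetrahydro-β,β-carotene-3,3'-diyl diacetate | CC(/C=C/C=C(C)/C=C/[C@@H]1[C@@H](C)[C@H](O[Si](C)(C)C(C)(C)C)[C@H](OC(C)=O)CC1(C)C)=C\C=C\C=C(C)\C=C\C=C(C)\C=C\[C@@H]1[C@@H](C)[C@H](O[Si](C)(C)C(C)(C)C)[C@H](OC(C)=O)CC1(C)C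
F11 | step 16 | (all-E,3R,4S,5R,6R,3'R,4'S,5'R,6'R)-4,4'-dihydroxy-5,6,5',6'-tetrahydro-β,β-carotene-3,3'-diyl diacetate | CC(/C=C/C=C(C)/C=C/[C@@H]1[C@@H](C)[C@H](O)[C@H](OC(C)=O)CC1(C)C)=C\C=C\C=C(C)\C=C\C=C(C)\C=C\[C@@H]1[C@@H](C)[C@H](O)[C@H](OC(C)=O)CC1(C)C
F12 | step 16 | (all-E,3R,4S,5R,6R,3'R,4'S,5'R,6'R)-4,4'-bis(sulfooxy)-5,6,5',6'-tetrahydro-β,β-carotene-3,3'-diyl diacetate | CC(/C=C/C=C(C)/C=C/[C@@H]1[C@@H](C)[C@H](OS(=O)(=O)O)[C@H](OC(C)=O)CC1(C)C)=C\C=C\C=C(C)\C=C\C=C(C)\C=C\[C@@H]1[C@@H](C)[C@H](OS(=O)(=O)O)[C@H](OC(C)=O)CC1(C)C
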